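If each pass through the catalyst intermediate can end in spent catalyst instead of target, ask first what a pass costs, then whether the catalyst outlasts the substrate, then whether the hours suffice.

| flask | substrate | free catalyst | temperature | remark | time |
|---|---|---|---|---|---|
| winter | 10 mM | 3 mM | −25 °C | run made earlier |  |
| noon | 15 mM | 3 mM | −8 °C | run made earlier |  |
| Sunday's | 20 mM | 3.0 mM | −20 °C |  | 2.5 h |
| Thursday's | 20 mM | 3.0 mM | 5 °C |  | 2.5 h |
| Friday's | 20 mM | 3.0 mM |  | at 5 °C until 80 min, from then on at −20 °C | 2.5 h |

winter run (percent of the substrate charged)

| time / h | target / % | substrate / % |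
|---|---|---|
| 0.200 | 55.9 | 14.7 |
| 0.333 | 79.0 | 1.6 |
| 0.500 | 85.2 | 0.4 |
| 0.667 | 87.3 | 0 |
| 1.00 | 87.5 | 0 |
| 1.50 | 86.9 | 0 |
| 2.50 | 88.1 | 0.7 |

noon run (percent of the substrate charged)

| time / min | target / % | substrate / % |
|---|---|---|
| 6.00 | 86.2 | 0 |
| 12.0 | 87.5 | 0 |
| 15.0 | 86.7 | 0 |
| 20.0 | 89.0 | 0.6 |
| 30.0 | 87.0 | 0 |
| 50.0 | 89.5 | 0 |
| 80.0 | 87.2 | 0 |

(standard deviation of a reading: 1 percentage point)

- steps under discussion: substrate + free catalyst -> catalyst intermediate; catalyst intermediate -> free catalyst + target; catalyst intermediate -> spent catalyst

* the best flask by amount of target, in percent of the substrate charged; "all alike" if 1.5 percentage points covers them all (Sunday's / Thursday's / Friday's / all alike)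
* amount of target at the end, in percent of the substrate charged, Sunday's
* amount of target at the end, in percent of the substrate charged, Thursday's
* amount of target at the end, in percent of the substrate charged, Friday's

With substrate reading 0.7% or less, the late readings of the winter and noon runs average 87.7% target, so a pass loses about 12.3%. The two runs agree within their scatter, but 5 °C lies above both, so there this loss is carried over untested.

Sunday's, Thursday's and Friday's each charge catalyst at 15.0% of the substrate. Divide that fraction by the loss per pass and you have the catalyst reserve, the number of substrate charges the catalyst can carry before it is spent: 1.22. That is above one, so substrate should be the limiting reagent, and about 82.0% of the catalyst should end spent.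

The winter run read 85.3% of its substrate taken in 0.200 h, so at that opening pace Sunday's charge, twice as large, needs 0.469 h. That pace belongs to −25 °C, colder than these flasks; I carry it over untested. Live catalyst should fall to 18.0% of its charge on the way. If the pace falls with it, the time grows about twice, to 0.981 h. That is less than the 2.5 h allowed and the 80 min before Friday's cooling. My own figure is therefore 87.7% in each flask.

The forecast says all alike, with 87.5% for each flask in a range of 85.5% to 88.7%; in its words, “substrate should still be fully consumed”.

The flasks give 87.3% for Sunday's, 87.7% for Thursday's and 87.7% for Friday's: all alike, as forecast.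

    substrate + free catalyst → catalyst intermediate (k = 1380 L mol⁻¹ min⁻¹, Ea = 46.0 kJ mol⁻¹)
    catalyst intermediate → free catalyst + target (k = 0.380 min⁻¹, Ea = 69.0 kJ mol⁻¹)
    catalyst intermediate → spent catalyst (k = 0.0554 min⁻¹, Ea = 68.0 kJ mol⁻¹)
    (constants at −20 °C)

Friday's flask ends with 0% substrate and 81.7% of its catalyst spent, beside the 82.0% reckoned from its reserve. Now raise Friday's substrate to 50 mM, holding the rest. Catalyst is then 6.00% of the substrate and the reserve is 0.488, below one. The reckoning therefore expects the catalyst to be spent first, with 42.8% target and 51.2% substrate left. That neighbouring flask ends with 100% of its catalyst spent, 43.0% target and 51% substrate left.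

(The numbers in the tables come from a simulation from invented constants, and the scatter is random.)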